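At early times in the north-east run, [L]/[E] is 0.0460 at 3.00 min; by 40.0 min this ring ratio ρ reads 0.636, still climbing.

| flask | E | temperature | remark | time |
|---|---|---|---|---|
| north-east | 0.55 M | 100 °C | run made earlier |  |
| teal | 0.30 M | 130 °C |  | 2.0 h |
| green | 0.50 M | 100 °C |  | 2.0 h |

north-east run (percent of the E charged)

| time / min | L / % | E / % |
|---|---|---|
| 3.00 | 4 | 87 |
| 6.00 | 7 | 79 |
| 10.0 | 12 | 68 |
| 15.0 | 10 | 58 |
| 25.0 | 17 | 43 |
| 40.0 | 21 | 33 |

(standard deviation of a reading: 1.5 percentage points)

- which of the two ends with the higher amount of L, in percent of the E charged ("neither" if they lie within 2 percentage points) (teal / green / neither)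
- L at the end, in percent of the E charged, teal
- L at the end, in percent of the E charged, green

- the earlier runs do not show what temperature does; that part of a forecast is a guess

My own reckoning: if the ring reopens, then once that step reaches equilibrium ρ stops moving, [L] = ρ[E], and L follows E down. The north-east readings put E near second order, so 1/[E], taken in units of the charge, rises in a straight line, by 2.03 over that run, and I take that rise to scale with charge and time. Green then keeps 15.3% of E. Its ρ is taken as still climbing, so L follows the share of lost E seen as L in the north-east run: 26.5%. Teal needs a guess, and I borrow the forecast's 8 times the rate. That shrinks 40.0 min to 5.00 min, short against 2.0 h, and leaves 3.63% of E. With ρ as read, also a guess at 130 °C, teal holds 2.31% of L.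

The forecast parts from this reckoning on teal: it has teal ending higher, with 30% in teal and 26% in green. Its ground: “The selectivity therefore seems independent of E level”.

The flasks give 0.665% of L in teal and 26.7% in green, so green ends higher.

    E ⇌ L (K = 4.80, k = 0.0120 min⁻¹, Ea = 115 kJ mol⁻¹, ΔH = −90.0 kJ mol⁻¹)
    2 E → D (k = 0.0110 M⁻¹ min⁻¹, Ea = 101 kJ mol⁻¹)
    E ⇌ X (K = 0.660, k = 0.0190 min⁻¹, Ea = 101 kJ mol⁻¹, ΔH = 4.00 kJ mol⁻¹)
    L → Q (k = 0.00680 min⁻¹, Ea = 121 kJ mol⁻¹)
    (constants at 100 °C)

In teal, E and L relax into each other, by their own step alone, with a half-life of 1.31 min, short against 2.0 h. Teal's ρ is 0.431 at 1.00 h and 0.429 at 2.00 h, lower than the 0.636 read in the north-east run at 100 °C, while E in teal drops from 6.98% to 1.55%. The neighbouring flask, teal charged with 1.2 M of E, keeps 0.722% of E at 2.00 h. Teal's ρ turns that into 0.310% of L, and the flask holds 0.311%.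

(All runs were generated by integration on assumed constants; noise was put on by code.)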